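**Retrosynthetic overview**
1. Last bond: the ring A–O–ring B diaryl ether, cut into a ring-A catechol monosulfate (sulfate already in place) and a ring-B/C aryl(2,4,6-trimethoxyphenyl)iodonium cation, joined first as an ion pair and coupled on adding base. This is the proposed new step.
2. Ring A monosulfate ⇒ 2,4-dibromophenol by Elbs persulfate ortho-oxidation, which puts the OSO3 group on the new oxygen, as in the target.
3. Ring-B/C iodonium ⇒ ring-B/C aryl iodide ⇒ 2,3,4-tribromo-6-iodophenol + (2,4-dibromophenyl)(TMP)iodonium salt (ring C).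
4. 2,3,4-Tribromo-6-iodophenol ⇒ 5-bromo-2-iodophenol by double bromination.
5. No ring is formed; all three benzene rings are bought. Order of joining: C onto B, then A onto B.

Assumption: the target has no stereocentre and no stable chiral axis, so no stereocontrol is needed; it is drawn as the free hydrogen sulfate, so the potassium salt is acidified at the end; all starting materials (1, 2, 5, 10) are taken as purchasable.

**Step 1**
Reactants: 1 2,4-dibromo-1-iodobenzene; 2 1,3,5-trimethoxybenzene
Product: 4 (2,4-dibromophenyl)(2,4,6-trimethoxyphenyl)iodonium tosylate, via 2,4-dibromo-1-[hydroxy(tosyloxy)-λ3-iodanyl]benzene 3 (not isolated)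
Conditions: mCPBA (1.1 equiv), TsOH·H2O (1.05 equiv), MeCN, 55 °C, 1 h; then 2 (1.05 equiv), 55 °C → rt; Et2O trituration
Reagents that add atoms: p-toluenesulfonic acid monohydrate, Cc1ccc(cc1)S(=O)(=O)O.O
Why: One-pot Koser-type oxidation of the aryl iodide to λ3-iodane 3 (its I–OH oxygen comes from mCPBA and leaves again as water), followed by electrophilic aromatic substitution on the very electron-rich arene 2, a standard diaryliodonium salt synthesis.

**Step 2**
Reactants: 5 5-bromo-2-iodophenol
Product: 6 2,3,4-tribromo-6-iodophenol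
Conditions: NBS (2.1 equiv), TsOH·H2O (10 mol%), MeCN, 0 °C → rt
Reagents that add atoms: N-bromosuccinimide, BrN1C(=O)CCC1=O
Why: Electrophilic aromatic bromination in which the OH group directs to its free para carbon (C4) and its one free ortho carbon (C6), giving the 4,5,6-tribromo pattern of ring B while the ortho iodine is kept.

**Step 3**
Reactants: 6 2,3,4-tribromo-6-iodophenol; 4 (2,4-dibromophenyl)(2,4,6-trimethoxyphenyl)iodonium tosylate
Product: 7 1,2,3-tribromo-4-(2,4-dibromophenoxy)-5-iodobenzene
Conditions: K2CO3 (1.5 equiv), MeCN, 60 °C; chromatography to remove the iodoarene by-product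
Reagents that add atoms: none
Why: Metal-free O-arylation of a phenoxide with an aryl(TMP)iodonium salt (ligand exchange and ligand coupling at iodine(III)); the electron-rich TMP group stays on iodine and the C–Br and C–I bonds are inert because no metal is present.

**Step 4**
Reactants: 7 1,2,3-tribromo-4-(2,4-dibromophenoxy)-5-iodobenzene; 2 1,3,5-trimethoxybenzene
Product: 9 [3,4,5-tribromo-2-(2,4-dibromophenoxy)phenyl](2,4,6-trimethoxyphenyl)iodonium tosylate, via 1,2,3-tribromo-4-(2,4-dibromophenoxy)-5-[hydroxy(tosyloxy)-λ3-iodanyl]benzene 8 (not isolated)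
Conditions: mCPBA (1.2 equiv), TsOH·H2O (1.2 equiv), MeCN/CHCl3, 65 °C, 2 h; then 2 (1.1 equiv), rt; Et2O trituration
Reagents that add atoms: p-toluenesulfonic acid monohydrate, Cc1ccc(cc1)S(=O)(=O)O.O
Why: Same Koser oxidation and electrophilic aromatic substitution as step 1 (oxygen of 8 from mCPBA, lost as water); TsOH instead of TfOH keeps the λ3-iodane too weak an electrophile to cyclise onto the deactivated dibromophenoxy ring, so only the far more nucleophilic 2 reacts.

**Step 5**
Reactants: 10 2,4-dibromophenol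
Product: 12 potassium 3,5-dibromo-2-hydroxyphenyl sulfate, via dipotassium 3,5-dibromo-2-oxidophenyl sulfate 11 (not isolated)
Conditions: K2S2O8 (1.0 equiv), KOH (2 equiv), H2O, 0 °C → rt, 24 h; then dilute H2SO4 to pH 6, Et2O wash (recovers 10), evaporate, extract with MeOH and crystallise
Reagents that add atoms: potassium peroxodisulfate, [K+].[K+].[O-]S(=O)(=O)OOS(=O)(=O)[O-]; potassium hydroxide, [K+].[OH-]
Why: Elbs persulfate oxidation, in which the phenolate of 10 attacks a peroxide oxygen of S2O8²⁻ through its only free ortho carbon (para is blocked by Br) and rearomatises, so the sulfate sits on the new oxygen next to the ring CH as in the target; a modest yield with recovered 10 is expected.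

**Step 6**
Reactants: 12 potassium 3,5-dibromo-2-hydroxyphenyl sulfate; 9 [3,4,5-tribromo-2-(2,4-dibromophenoxy)phenyl](2,4,6-trimethoxyphenyl)iodonium tosylate
Product: 16 3,5-dibromo-2-[3,4,5-tribromo-2-(2,4-dibromophenoxy)phenoxy]phenyl hydrogen sulfate (bromoiesol A sulfate), via [3,4,5-tribromo-2-(2,4-dibromophenoxy)phenyl](2,4,6-trimethoxyphenyl)iodonium 3,5-dibromo-2-hydroxyphenyl sulfate 13 (not isolated), via potassium 3,5-dibromo-2-({[3,4,5-tribromo-2-(2,4-dibromophenoxy)phenyl](2,4,6-trimethoxyphenyl)-λ3-iodanyl}oxy)phenyl sulfate 14 (not isolated), via potassium 3,5-dibromo-2-[3,4,5-tribromo-2-(2,4-dibromophenoxy)phenoxy]phenyl sulfate 15 (not isolated)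
Conditions: 12 and 9 (1.05 equiv), MeCN, rt, 1 h (KOTs precipitates); then powdered K2CO3 (1.5 equiv), 0 → 50 °C; evaporate, Et2O trituration (removes the iodoarene by-product); then 1 M HCl, EtOAc, 0 °C, dry and concentrate cold
Reagents that add atoms: none
Why: Proposed new method: sulfate-retentive, protecting-group-free O-arylation in which the catechol monosulfate is first installed as the counter-ion of the iodonium cation and then coupled by base. Anion metathesis of 12 with 9, driven by precipitation of potassium tosylate from MeCN, gives ion pair 13, in which the ArOSO3⁻ group is non-nucleophilic, base-stable and not a leaving group, so nothing couples until base is added. Carbonate then removes the acidic phenol proton (OH flanked by Br and OSO3⁻, para to Br) inside the ion pair, and the phenoxide binds iodine(III) to give the T-shaped λ3-iodane 14. Three-centre ligand coupling joins O to the ipso carbon of the electron-poor, ortho-substituted ring-B aryl while the electron-rich TMP group stays on iodine. No metal is present, so the seven C–Br bonds are untouched, and the electron-poor phenoxide should not reduce iodine(III) by electron transfer. The closest known reaction type is the base-mediated, metal-free O-arylation of phenols with diaryliodonium or aryl(TMP)iodonium salts, which has not been shown for a nucleophile bearing a free sulfate monoester, for a nucleophile delivered as the iodonium counter-ion, or with an ortho-aryloxy pentabromo aryl donor. Cold acidification of 15 then gives the free acid 16.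

**Compound list**
1 | 2,4-dibromo-1-iodobenzene | Ic1ccc(Br)cc1Br | starting material
2 | 1,3,5-trimethoxybenzene | COc1cc(OC)cc(OC)c1 | starting material
3 | 2,4-dibromo-1-[hydroxy(tosyloxy)-λ3-iodanyl]benzene | OI(OS(=O)(=O)c1ccc(C)cc1)c1ccc(Br)cc1Br | intermediate (not isolated)
4 | (2,4-dibromophenyl)(2,4,6-trimethoxyphenyl)iodonium tosylate | COc1cc(OC)c([I+]c2ccc(Br)cc2Br)c(OC)c1.Cc1ccc(cc1)S(=O)(=O)[O-] | intermediate
5 | 5-bromo-2-iodophenol | Oc1cc(Br)ccc1I | starting material
6 | 2,3,4-tribromo-6-iodophenol | Oc1c(Br)c(Br)c(Br)cc1I | intermediate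
7 | 1,2,3-tribromo-4-(2,4-dibromophenoxy)-5-iodobenzene | Ic1cc(Br)c(Br)c(Br)c1Oc1ccc(Br)cc1Br | intermediate
8 | 1,2,3-tribromo-4-(2,4-dibromophenoxy)-5-[hydroxy(tosyloxy)-λ3-iodanyl]benzene | OI(OS(=O)(=O)c1ccc(C)cc1)c1cc(Br)c(Br)c(Br)c1Oc1ccc(Br)cc1Br | intermediate (not isolated)
9 | [3,4,5-tribromo-2-(2,4-dibromophenoxy)phenyl](2,4,6-trimethoxyphenyl)iodonium tosylate | COc1cc(OC)c([I+]c2cc(Br)c(Br)c(Br)c2Oc2ccc(Br)cc2Br)c(OC)c1.Cc1ccc(cc1)S(=O)(=O)[O-] | intermediate
10 | 2,4-dibromophenol | Oc1ccc(Br)cc1Br | starting material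
11 | dipotassium 3,5-dibromo-2-oxidophenyl sulfate | [K+].[K+].[O-]c1c(Br)cc(Br)cc1OS(=O)(=O)[O-] | intermediate (not isolated)
12 | potassium 3,5-dibromo-2-hydroxyphenyl sulfate | [K+].Oc1c(Br)cc(Br)cc1OS(=O)(=O)[O-] | intermediate
13 | [3,4,5-tribromo-2-(2,4-dibromophenoxy)phenyl](2,4,6-trimethoxyphenyl)iodonium 3,5-dibromo-2-hydroxyphenyl sulfate | COc1cc(OC)c([I+]c2cc(Br)c(Br)c(Br)c2Oc2ccc(Br)cc2Br)c(OC)c1.Oc1c(Br)cc(Br)cc1OS(=O)(=O)[O-] | intermediate (not isolated)
14 | potassium 3,5-dibromo-2-({[3,4,5-tribromo-2-(2,4-dibromophenoxy)phenyl](2,4,6-trimethoxyphenyl)-λ3-iodanyl}oxy)phenyl sulfate | [K+].COc1cc(OC)c(I(Oc2c(Br)cc(Br)cc2OS(=O)(=O)[O-])c2cc(Br)c(Br)c(Br)c2Oc2ccc(Br)cc2Br)c(OC)c1 | intermediate (not isolated)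
15 | potassium 3,5-dibromo-2-[3,4,5-tribromo-2-(2,4-dibromophenoxy)phenoxy]phenyl sulfate | [K+].[O-]S(=O)(=O)Oc1cc(Br)cc(Br)c1Oc1cc(Br)c(Br)c(Br)c1Oc1ccc(Br)cc1Br | intermediate (not isolated)
16 | 3,5-dibromo-2-[3,4,5-tribromo-2-(2,4-dibromophenoxy)phenoxy]phenyl hydrogen sulfate (bromoiesol A sulfate) | O=S(=O)(O)Oc1cc(Br)cc(Br)c1Oc1cc(Br)c(Br)c(Br)c1Oc1ccc(Br)cc1Br | target

**Totals**
Total step count: 6. Longest linear sequence: 4 steps (5 → 6 → 7 → 9 → 16; steps 2, 3, 4, 6).

**Three steps most likely to fail**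

Step 6 (the proposed new step). The ion pair may not form cleanly, the hindered phenoxide may couple slowly, or the sulfate may cause solubility or side-reaction problems. The fallback uses known chemistry only and installs the sulfate last. It sets out from iodonium salt 9. Known O-arylation (K2CO3, MeCN, 60 °C) of purchased 2,4-dibromo-6-methoxyphenol F1 gives 1,2,3-tribromo-5-(2,4-dibromo-6-methoxyphenoxy)-4-(2,4-dibromophenoxy)benzene F2. BBr3 in CH2Cl2 (−78 → 0 °C) cleaves only the methyl ether and gives 3,5-dibromo-2-[3,4,5-tribromo-2-(2,4-dibromophenoxy)phenoxy]phenol F3. Sulfation with Me3N·SO3 and K2CO3 in DMF gives the potassium salt 15, where the fallback comes back to the route; cold acidification then gives 16 as in step 6.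

Step 5 (Elbs oxidation). The electron-poor phenolate may react slowly and give a low yield. The fallback builds the catechol first and sets the sulfate by ring opening. It sets out from purchased 3,5-dibromo-2-hydroxybenzaldehyde F4, used in place of 10. Dakin oxidation (H2O2, aqueous NaOH) gives 3,5-dibromobenzene-1,2-diol F5. SO2Cl2 and pyridine in CH2Cl2 (−78 → 0 °C) give the cyclic sulfate 4,6-dibromo-1,3,2-benzodioxathiole 2,2-dioxide F6. Cold KOH (2 equiv, aqueous MeCN, 0 °C) attacks sulfur and expels the more acidic, bromine-flanked phenoxide, which gives 11. The fallback comes back to the route at 11, which is neutralised to 12 as in step 5.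

Step 2 (double bromination). Bromine may attack the iodine-bearing carbon and scramble the halogens. The fallback introduces iodine last by a Sandmeyer reaction. It sets out from iodonium salt 4 and from purchased 5-bromo-2-nitrophenol F7, used in place of 5. Br2 with NaOAc in AcOH gives 2,3,4-tribromo-6-nitrophenol F8, since OH and NO2 direct to the same two carbons. O-Arylation with 4 (K2CO3, DMF, 80 °C) gives 1,2,3-tribromo-4-(2,4-dibromophenoxy)-5-nitrobenzene F9. Fe and NH4Cl in aqueous EtOH give 3,4,5-tribromo-2-(2,4-dibromophenoxy)aniline F10. NaNO2 in H2SO4/AcOH at 0 °C gives 3,4,5-tribromo-2-(2,4-dibromophenoxy)benzenediazonium hydrogen sulfate F11, and KI converts it into 7, where the fallback comes back to the route.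

**Further compounds**
F1 | step 6 | 2,4-dibromo-6-methoxyphenol | COc1cc(Br)cc(Br)c1O
F2 | step 6 | 1,2,3-tribromo-5-(2,4-dibromo-6-methoxyphenoxy)-4-(2,4-dibromophenoxy)benzene | COc1cc(Br)cc(Br)c1Oc1cc(Br)c(Br)c(Br)c1Oc1ccc(Br)cc1Br
F3 | step 6 | 3,5-dibromo-2-[3,4,5-tribromo-2-(2,4-dibromophenoxy)phenoxy]phenol | Oc1cc(Br)cc(Br)c1Oc1cc(Br)c(Br)c(Br)c1Oc1ccc(Br)cc1Br
F4 | step 5 | 3,5-dibromo-2-hydroxybenzaldehyde | O=Cc1cc(Br)cc(Br)c1O
F5 | step 5 | 3,5-dibromobenzene-1,2-diol | Oc1cc(Br)cc(Br)c1O
F6 | step 5 | 4,6-dibromo-1,3,2-benzodioxathiole 2,2-dioxide | O=S1(=O)Oc2cc(Br)cc(Br)c2O1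
F7 | step 2 | 5-bromo-2-nitrophenol | Oc1cc(Br)ccc1[N+](=O)[O-]
F8 | step 2 | 2,3,4-tribromo-6-nitrophenol | Oc1c(Br)c(Br)c(Br)cc1[N+](=O)[O-]
F9 | step 2 | 1,2,3-tribromo-4-(2,4-dibromophenoxy)-5-nitrobenzene | [O-][N+](=O)c1cc(Br)c(Br)c(Br)c1Oc1ccc(Br)cc1Br
F10 | step 2 | 3,4,5-tribromo-2-(2,4-dibromophenoxy)aniline | Nc1cc(Br)c(Br)c(Br)c1Oc1ccc(Br)cc1Br
F11 | step 2 | 3,4,5-tribromo-2-(2,4-dibromophenoxy)benzenediazonium hydrogen sulfate | N#[N+]c1cc(Br)c(Br)c(Br)c1Oc1ccc(Br)cc1Br.OS(=O)(=O)[O-]
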